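The constants of this flask are hidden from us, so we start from two rates that need none.

| flask | starting material | partner | free catalyst | time |
|---|---|---|---|---|
| north | 0.600 M | 0.720 M | 0.0600 M |  |
| north-east | 0.360 M | 0.480 M | 0.0600 M |  |
| east | 0.600 M | 0.720 M | 0.180 M |  |
| south | 1.80 M | 0.720 M | 0.0200 M | 60 min |

- north run (time / min: [target] / M): 8.6: 0.061; 17: 0.113; 26: 0.176; 34: 0.235; 43: 0.279; 51: 0.314; 60: 0.359
- north-east run (time / min: [target] / M): 8.6: 0.044; 17: 0.079; 26: 0.118; 34: 0.162; 43: 0.178; 51: 0.210; 60: 0.249
- east run (time / min: [target] / M): 8.6: 0.119; 17: 0.210; 26: 0.292; 34: 0.372; 43: 0.435; 51: 0.473; 60: 0.514

(standard deviation of a reading: 0.005 M)

- Overall: starting material + partner -> target, with free catalyst as catalyst.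
- Constant volume, constant temperature.
- Bound and free are read together.
- "The second partner" is partner.
- An order is taken over about fifteen percent of the charge, up and down.

* reaction order in [free catalyst] at the outset, round the charge of the north run, defined at two percent of the starting material turned into target
* the north-east run starts with 0.240 M less of starting material and of partner than the north run, and with no target. Compared where both hold the same amount of starting material, once fifteen percent of what the north-east run was charged with has turned into target, is the north-east run faster, slower or alike (within a tenth)?
* target in the south run at 60 min, as a share of the starting material charged

The north and east runs hold the same starting material (0.600 M) and partner (0.720 M) and differ in catalyst, 0.0600 M against 0.180 M. The ratio of their rates therefore speaks of the catalyst with the other charges held. For each rate we take the target at the first reading, 8.6 min, divided by that time: 0.00709 M min⁻¹ in the north run and 0.0138 M min⁻¹ in the east run. Their ratio is 1.95, less than the catalyst ratio of 3.00. That gives 0.608 as the catalyst order, the power of the catalyst charge that the rate follows with the other charges held. It is a reading: the scatter is 8.20% of the north value, and the step is wider than the one asked.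

The south run holds a third of the north catalyst and the same partner, here the limiting reagent at 0.720 M against 1.80 M of starting material. Carrying the order over, we put its rate at 0.513 of the north run's. The north target at 60 min, 0.359 M, then scales to 0.184 M, or 10.2% of the south charge. This counts the larger starting material for nothing, and that is a choice of ours, not something the readings force: the north-east run holds 0.600 of the north starting material but 0.667 of the north partner, so the runs do bear on the two orders, and our scaling doesn't use them.

The forecast gives an order of 0.63, alike and 9.5%, a little from ours on the two numbers, and it expects the south run to go “with the order drifting upward at low loading”. We side with it on the north-east question.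

The flask gives an order of 0.55, alike (a rate ratio of 1.0) and 22.4%, which is 13 percentage points above the forecast.

    free catalyst + starting material → loaded catalyst + by-product (3.198 M⁻¹ min⁻¹)
    loaded catalyst + partner → target + free catalyst (3.594 M⁻¹ min⁻¹)
    2 free catalyst ⇌ resting dimer, settled at all times (189.0 M⁻¹)
    2 starting material ⇌ idle substrate dimer, settled at all times (3.750 M⁻¹)

In the north and east runs, loading and the handing-on to partner ran side by side while both dimers stayed in balance with their free forms, and half the charge had turned at 47.2 min in the north run and 26.0 min in the east run, a ratio of 1.82 beside the 1.95 that the order stands on. The same two steps ran in the south run with 1.80 M of starting material present, and against the 0.184 M scaled by the order it made 0.403 M, twice that, or 22.4% of its charge.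

The earlier runs and the new flask are calculated from invented constants, noise included.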